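**Strategy**

Everything rests on taking ring A apart into a vinylketene and an ynol ether. Its C2 with the 2-oxygen is the ketene carbonyl, C3 and C4 with the 4-oxygen are the two carbons of ethoxyacetylene, C5 is a former diazo carbon, and C6 with its methyl, C1 and the depside carbonyl come from an enoate. One photochemical operation, forming C5–C6, C2–C3, C4–C5 and C1–C2, should turn the ring B ester of (2E)-5-diazo-3-methyl-4-oxopent-2-enoic acid into the complete depside skeleton, with the meta-related ring A oxygens already differentiated as free 2-OH and 4-OEt. The precursor is therefore the fully substituted, chlorinated ring B phenol carrying an E-configured α′-diazo enoate on its 4-oxygen.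

Key step: step 6

**Remarks on the chemistry (assumptions and design choices)**

- Numbering: ring A is the formyl-bearing benzoyl ring, counted from the carbon that carries the depside carbonyl (C1; 2-OH, 3-CHO, 4-OH, 5-Cl, 6-CH3). Ring B is the methyl benzoate ring. The target has no stereocentre; the only stereo-element in the route is the E alkene of compounds 5 to 14.
- Atom origin: ring A C2 is the ketone carbonyl carbon of the diazo ketone and C5 is its diazo carbon. The Wolff shift therefore makes C5–C6, so the key step forms four ring A bonds, not three.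
- Alkene geometry: the enoate is used as the E isomer (ester trans to the diazoacetyl group), not the Z (citraconate-type) isomer. A Z aryl half-ester would tend to re-close to the anhydride and expel the acidic phenol. A Z vinylketene could also close through its ester carbonyl oxygen to a 6-aryloxypyran-2-one. The E isomer avoids both and gives the same arene, because the alkene ends up inside ring A.
- Diazo group: it is introduced by diazo transfer to a methyl ketone, not by acylating diazomethane, because diazomethane adds as a 1,3-dipole to this doubly activated alkene.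
- Light: the photolysis uses light above 300 nm, which the diazo enone absorbs, to spare the aryl chloride and the aryl ester.

**Route**

Step 1
Reactants: 1 methyl 2,4-dihydroxy-3,6-dimethylbenzoate
Product: 2 methyl 5-chloro-2,4-dihydroxy-3,6-dimethylbenzoate
Conditions: SO2Cl2 (1.05 equiv), Et2O–CH2Cl2, 0 °C → rt
Reagents that add atoms: sulfuryl chloride, ClS(Cl)(=O)=O
Why: Electrophilic aromatic chlorination should occur only at C5, the sole unsubstituted ring position, which is ortho to the 4-OH and para to the 2-OH.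

Step 2
Reactants: 3 butane-2,3-dione (in excess); 4 tert-butyl (triphenyl-λ5-phosphanylidene)acetate
Product: 5 tert-butyl (2E)-3-methyl-4-oxopent-2-enoate
Conditions: CH2Cl2, rt
Reagents that add atoms: none
Why: Wittig olefination of one of the two equivalent carbonyls by an ester-stabilised ylide should give the E enoate (ester trans to acetyl) through the less crowded oxaphosphetane, with the excess of 3 holding back a second olefination.

Step 3
Reactants: 5 tert-butyl (2E)-3-methyl-4-oxopent-2-enoate
Product: 6 (2E)-3-methyl-4-oxopent-2-enoic acid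
Conditions: CF3CO2H, CH2Cl2, rt
Reagents that add atoms: none
Why: Acidolysis of the tert-butyl ester by loss of isobutene leaves the ene-dione untouched, and any Z acid carried over would close to its lactol and be removed on crystallisation.

Step 4
Reactants: 6 (2E)-3-methyl-4-oxopent-2-enoic acid; 2 methyl 5-chloro-2,4-dihydroxy-3,6-dimethylbenzoate
Product: 8 methyl 5-chloro-2-hydroxy-3,6-dimethyl-4-{[(2E)-3-methyl-4-oxopent-2-enoyl]oxy}benzoate, via (2E)-3-methyl-4-oxopent-2-enoyl chloride 7 (not isolated)
Conditions: (COCl)2, DMF (cat.), CH2Cl2, 0 °C → rt; then 2, pyridine, CH2Cl2, 0 °C → rt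
Reagents that add atoms: oxalyl chloride, ClC(=O)C(=O)Cl (chlorine of intermediate 7 only; none remains in 8)
Why: Acid chloride formation followed by pyridine-mediated O-acylation should take place at the more acidic, non-chelated 4-OH of 2, because the 2-OH is held in a hydrogen bond to the ester carbonyl, and the E geometry keeps the acid chloride from closing to a cyclic pseudo-chloride.

Step 5
Reactants: 8 methyl 5-chloro-2-hydroxy-3,6-dimethyl-4-{[(2E)-3-methyl-4-oxopent-2-enoyl]oxy}benzoate
Product: 10 methyl 5-chloro-4-{[(2E)-5-diazo-3-methyl-4-oxopent-2-enoyl]oxy}-2-hydroxy-3,6-dimethylbenzoate, via trifluoroacetyl diketone 9 (not isolated)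
Conditions: LiN(SiMe3)2 (2.2 equiv), THF, −78 °C; CF3CO2CH2CF3; aq. HCl; then MsN3, Et3N, H2O, MeCN, rt
Reagents that add atoms: methanesulfonyl azide, CS(=O)(=O)N=[N+]=[N-] (the two diazo nitrogens); 2,2,2-trifluoroethyl trifluoroacetate, FC(F)(F)C(=O)OCC(F)(F)F (trifluoroacetyl group of intermediate 9 only)
Why: In this detrifluoroacetylative diazo transfer the phenol is deprotonated first, the kinetic α′ enolate of the methyl ketone is C-trifluoroacetylated, and the activated diketone 9 then accepts the diazo group from the sulfonyl azide with loss of the trifluoroacetyl group, which is the standard entry to α′-diazo enones.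

Step 6
Reactants: 10 methyl 5-chloro-4-{[(2E)-5-diazo-3-methyl-4-oxopent-2-enoyl]oxy}-2-hydroxy-3,6-dimethylbenzoate; 11 ethoxyacetylene
Product: 16 methyl 5-chloro-4-[(4-ethoxy-2-hydroxy-6-methylbenzoyl)oxy]-2-hydroxy-3,6-dimethylbenzoate, via vinylketene 12 (not isolated), via 3-ethoxy-4-alkenylcyclobutenone 13 (not isolated), via dienylketene 14 (not isolated), via cyclohexa-2,4-dienone 15 (not isolated)
Conditions: 11 (3 equiv), ClCH2CH2Cl, hν (medium-pressure Hg lamp, Pyrex filter, λ > 300 nm), 20 °C; then 80 °C
Reagents that add atoms: none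
Why: Excitation of the diazo ketone expels N2 and the alkenyl group shifts to the carbene carbon (Wolff rearrangement, forming C5–C6) to give vinylketene 12, whose electrophilic carbonyl carbon is attacked by the nucleophilic CH terminus of the ynol ether in a regioselective [2+2] cycloaddition (C2–C3 and C4–C5) that gives cyclobutenone 13. Warming opens 13 by a reversible 4π electrocyclic ring opening to dienylketene 14, which closes ring A by a thermal disrotatory 6π electrocyclisation (C1–C2) to dienone 15, and enolisation of its doubly activated C1–H gives the aromatic salicylate 16. The closest known reaction type is the Danheiser benzannulation in its photochemical Wolff variant, in which α′-diazo enones and alkoxyalkynes give resorcinol monoethers with this oxygen pattern. No stereocentre survives, since the sp3 carbons of 13 and 15 are erased by ring opening and aromatisation. The step needs the [2+2] regiochemistry that joins the ethoxy-bearing carbon to the ketene α-carbon, which the polarisation of both partners secures, and it needs the alkyne to outrun O–H capture of the ketene, which the excess of 11 and the hydrogen-bonded, flanked ring B hydroxyl should secure. The E enoate geometry keeps the ester carbonyl away from the ketene carbon, which rules out oxa-6π closure to a pyranone, and places the ester on the outside of the closing triene terminus.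

Step 7
Reactants: 16 methyl 5-chloro-4-[(4-ethoxy-2-hydroxy-6-methylbenzoyl)oxy]-2-hydroxy-3,6-dimethylbenzoate
Product: 18 methyl 5-chloro-4-[(4-ethoxy-3-formyl-2-hydroxy-6-methylbenzoyl)oxy]-2-hydroxy-3,6-dimethylbenzoate, via chloro(methoxy)methyl arene 17 (not isolated)
Conditions: Cl2CHOMe, TiCl4, CH2Cl2, 0 °C → rt; then aq. HCl
Reagents that add atoms: dichloromethyl methyl ether, COC(Cl)Cl; water, O
Why: In this Rieche formylation the titanium bound to the ring A 2-oxygen should deliver the activated dichloromethyl ether to the ortho carbon C3, which is also ortho to the ethoxy group, while ring B has no free position and the α-chloro ether is hydrolysed to the aldehyde on work-up.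

Step 8
Reactants: 18 methyl 5-chloro-4-[(4-ethoxy-3-formyl-2-hydroxy-6-methylbenzoyl)oxy]-2-hydroxy-3,6-dimethylbenzoate
Product: 19 methyl 5-chloro-4-[(3-formyl-2,4-dihydroxy-6-methylbenzoyl)oxy]-2-hydroxy-3,6-dimethylbenzoate
Conditions: BCl3, CH2Cl2, −78 → 0 °C; then H2O
Reagents that add atoms: none
Why: Chelation-assisted Lewis acid ether cleavage should remove only the ethyl group, because boron held between the aldehyde oxygen and the neighbouring 4-ethoxy oxygen activates that ether for chloride attack while the two esters stay intact at low temperature.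

Step 9
Reactants: 19 methyl 5-chloro-4-[(3-formyl-2,4-dihydroxy-6-methylbenzoyl)oxy]-2-hydroxy-3,6-dimethylbenzoate
Product: 20 methyl 5-chloro-4-[(5-chloro-3-formyl-2,4-dihydroxy-6-methylbenzoyl)oxy]-2-hydroxy-3,6-dimethylbenzoate
Conditions: SO2Cl2 (1.05 equiv), CH2Cl2–Et2O, 0 °C → rt, dark
Reagents that add atoms: sulfuryl chloride, ClS(Cl)(=O)=O
Why: Electrophilic aromatic chlorination should take place at ring A C5, the only aromatic C–H left in the molecule and one that is ortho to the 4-OH and para to the 2-OH, while exclusion of light avoids radical attack on the aldehyde.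

**Compound list**

1 | methyl 2,4-dihydroxy-3,6-dimethylbenzoate | COC(=O)c1c(C)cc(O)c(C)c1O | starting material
2 | methyl 5-chloro-2,4-dihydroxy-3,6-dimethylbenzoate | COC(=O)c1c(C)c(Cl)c(O)c(C)c1O | intermediate
3 | butane-2,3-dione | CC(=O)C(C)=O | starting material
4 | tert-butyl (triphenyl-λ5-phosphanylidene)acetate | CC(C)(C)OC(=O)C=P(c1ccccc1)(c1ccccc1)c1ccccc1 | starting material
5 | tert-butyl (2E)-3-methyl-4-oxopent-2-enoate | CC(=O)/C(C)=C/C(=O)OC(C)(C)C | intermediate
6 | (2E)-3-methyl-4-oxopent-2-enoic acid | CC(=O)/C(C)=C/C(=O)O | intermediate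
7 | (2E)-3-methyl-4-oxopent-2-enoyl chloride | CC(=O)/C(C)=C/C(=O)Cl | intermediate
8 | methyl 5-chloro-2-hydroxy-3,6-dimethyl-4-{[(2E)-3-methyl-4-oxopent-2-enoyl]oxy}benzoate | COC(=O)c1c(C)c(Cl)c(OC(=O)/C=C(\C)C(C)=O)c(C)c1O | intermediate
9 | methyl 5-chloro-2-hydroxy-3,6-dimethyl-4-{[(2E)-7,7,7-trifluoro-3-methyl-4,6-dioxohept-2-enoyl]oxy}benzoate | COC(=O)c1c(C)c(Cl)c(OC(=O)/C=C(\C)C(=O)CC(=O)C(F)(F)F)c(C)c1O | intermediate
10 | methyl 5-chloro-4-{[(2E)-5-diazo-3-methyl-4-oxopent-2-enoyl]oxy}-2-hydroxy-3,6-dimethylbenzoate | COC(=O)c1c(C)c(Cl)c(OC(=O)/C=C(\C)C(=O)C=[N+]=[N-])c(C)c1O | intermediate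
11 | ethoxyacetylene (ethoxyethyne) | C#COCC | starting material
12 | methyl 5-chloro-2-hydroxy-3,6-dimethyl-4-{[(2E)-3-methyl-5-oxopenta-2,4-dienoyl]oxy}benzoate (vinylketene) | COC(=O)c1c(C)c(Cl)c(OC(=O)/C=C(\C)C=C=O)c(C)c1O | intermediate
13 | methyl 5-chloro-4-{[(2E)-3-(2-ethoxy-4-oxocyclobut-2-en-1-yl)but-2-enoyl]oxy}-2-hydroxy-3,6-dimethylbenzoate (racemic) | COC(=O)c1c(C)c(Cl)c(OC(=O)/C=C(\C)C2C(=O)C=C2OCC)c(C)c1O | intermediate
14 | methyl 5-chloro-4-{[(2E,4E)-5-ethoxy-3-methyl-7-oxohepta-2,4,6-trienoyl]oxy}-2-hydroxy-3,6-dimethylbenzoate (dienylketene) | COC(=O)c1c(C)c(Cl)c(OC(=O)/C=C(\C)/C=C(OCC)\C=C=O)c(C)c1O | intermediate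
15 | methyl 5-chloro-4-[(4-ethoxy-2-methyl-6-oxocyclohexa-2,4-diene-1-carbonyl)oxy]-2-hydroxy-3,6-dimethylbenzoate (racemic) | COC(=O)c1c(C)c(Cl)c(OC(=O)C2C(C)=CC(OCC)=CC2=O)c(C)c1O | intermediate
16 | methyl 5-chloro-4-[(4-ethoxy-2-hydroxy-6-methylbenzoyl)oxy]-2-hydroxy-3,6-dimethylbenzoate | COC(=O)c1c(C)c(Cl)c(OC(=O)c2c(C)cc(OCC)cc2O)c(C)c1O | intermediate
17 | methyl 5-chloro-4-({3-[chloro(methoxy)methyl]-4-ethoxy-2-hydroxy-6-methylbenzoyl}oxy)-2-hydroxy-3,6-dimethylbenzoate (racemic) | COC(=O)c1c(C)c(Cl)c(OC(=O)c2c(C)cc(OCC)c(C(Cl)OC)c2O)c(C)c1O | intermediate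
18 | methyl 5-chloro-4-[(4-ethoxy-3-formyl-2-hydroxy-6-methylbenzoyl)oxy]-2-hydroxy-3,6-dimethylbenzoate | COC(=O)c1c(C)c(Cl)c(OC(=O)c2c(C)cc(OCC)c(C=O)c2O)c(C)c1O | intermediate
19 | methyl 5-chloro-4-[(3-formyl-2,4-dihydroxy-6-methylbenzoyl)oxy]-2-hydroxy-3,6-dimethylbenzoate | COC(=O)c1c(C)c(Cl)c(OC(=O)c2c(C)cc(O)c(C=O)c2O)c(C)c1O | intermediate
20 | methyl 5-chloro-4-[(5-chloro-3-formyl-2,4-dihydroxy-6-methylbenzoyl)oxy]-2-hydroxy-3,6-dimethylbenzoate | COC(=O)c1c(C)c(Cl)c(OC(=O)c2c(C)c(Cl)c(O)c(C=O)c2O)c(C)c1O | target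

**Step count and risks**

Total steps: 9. Longest linear sequence: 8 steps (3 → 5 → 6 → 8 → 10 → 16 → 18 → 19 → 20); the ring B branch (1 → 2) joins at step 4.

Steps most likely to fail:

1. Step 6. The vinylketene may be captured by a phenolic O–H instead of the alkyne. The enoate may also isomerise photochemically to the Z form and close through its ester oxygen, and light absorbed by the ring B chromophore may slow the Wolff step. Fallback (sets out from 2, returns at 16): ring A is taken from an intact arene instead of being built. Commercial methyl 2,4-dihydroxy-6-methylbenzoate F1 would be ethylated at its non-chelated 4-OH (EtI, K2CO3, acetone, reflux) to methyl 4-ethoxy-2-hydroxy-6-methylbenzoate F2. Saponification (KOH, aqueous DMSO, 80 °C; cold acidification) would give 4-ethoxy-2-hydroxy-6-methylbenzoic acid F3. Trifluoroacetic anhydride in toluene would convert this into 4-ethoxy-2-hydroxy-6-methylbenzoic trifluoroacetic anhydride F4, which should acylate the 4-OH of 2 in the same flask to give 16.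

2. Step 5. The amide base or the ketone enolate may attack the aryl ester or add to the ene-dione of a second molecule, and the trifluoroethoxide released in the acylation may transesterify the aryl ester, all in competition with C-trifluoroacetylation. Fallback (sets out from 6, returns at 10): the diazo group is installed before the aryl ester exists. Acid 6 would be esterified (2-(trimethylsilyl)ethanol, DCC, DMAP) to 2-(trimethylsilyl)ethyl (2E)-3-methyl-4-oxopent-2-enoate F5. The same enolate trifluoroacetylation would give 2-(trimethylsilyl)ethyl (2E)-7,7,7-trifluoro-3-methyl-4,6-dioxohept-2-enoate F6, and diazo transfer would give 2-(trimethylsilyl)ethyl (2E)-5-diazo-3-methyl-4-oxopent-2-enoate F7. Fluoride (Bu4NF, THF, 0 °C) would then release (2E)-5-diazo-3-methyl-4-oxopent-2-enoic acid F8, which would be coupled at once with 2 (EDC·HCl, DMAP, CH2Cl2, 0 °C) to give 10.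

3. Step 7. Site selectivity may be poor, with attack para to the 2-OH at C5 competing with the titanium-directed attack at C3. Fallback (sets out from 16, returns at 20): C5 is blocked before the formyl group is introduced. SO2Cl2 (1 equiv) should chlorinate 16 para to the ring A 2-OH to give methyl 5-chloro-4-[(5-chloro-4-ethoxy-2-hydroxy-6-methylbenzoyl)oxy]-2-hydroxy-3,6-dimethylbenzoate F9. The same TiCl4-mediated formylation can then reach only C3. It should pass through methyl 5-chloro-4-({5-chloro-3-[chloro(methoxy)methyl]-4-ethoxy-2-hydroxy-6-methylbenzoyl}oxy)-2-hydroxy-3,6-dimethylbenzoate F10 to the aldehyde methyl 5-chloro-4-[(5-chloro-4-ethoxy-3-formyl-2-hydroxy-6-methylbenzoyl)oxy]-2-hydroxy-3,6-dimethylbenzoate F11. BCl3 cleavage of the ethyl ether next to the aldehyde would then give 20 directly.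

**Further compounds**

F1 | step 6 | methyl 2,4-dihydroxy-6-methylbenzoate | COC(=O)c1c(C)cc(O)cc1O
F2 | step 6 | methyl 4-ethoxy-2-hydroxy-6-methylbenzoate | CCOc1cc(C)c(C(=O)OC)c(O)c1
F3 | step 6 | 4-ethoxy-2-hydroxy-6-methylbenzoic acid | CCOc1cc(C)c(C(=O)O)c(O)c1
F4 | step 6 | 4-ethoxy-2-hydroxy-6-methylbenzoic trifluoroacetic anhydride | CCOc1cc(C)c(C(=O)OC(=O)C(F)(F)F)c(O)c1
F5 | step 5 | 2-(trimethylsilyl)ethyl (2E)-3-methyl-4-oxopent-2-enoate | CC(=O)/C(C)=C/C(=O)OCC[Si](C)(C)C
F6 | step 5 | 2-(trimethylsilyl)ethyl (2E)-7,7,7-trifluoro-3-methyl-4,6-dioxohept-2-enoate | C[Si](C)(C)CCOC(=O)/C=C(\C)C(=O)CC(=O)C(F)(F)F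
F7 | step 5 | 2-(trimethylsilyl)ethyl (2E)-5-diazo-3-methyl-4-oxopent-2-enoate | C[Si](C)(C)CCOC(=O)/C=C(\C)C(=O)C=[N+]=[N-]
F8 | step 5 | (2E)-5-diazo-3-methyl-4-oxopent-2-enoic acid | OC(=O)/C=C(\C)C(=O)C=[N+]=[N-]
F9 | step 7 | methyl 5-chloro-4-[(5-chloro-4-ethoxy-2-hydroxy-6-methylbenzoyl)oxy]-2-hydroxy-3,6-dimethylbenzoate | COC(=O)c1c(C)c(Cl)c(OC(=O)c2c(C)c(Cl)c(OCC)cc2O)c(C)c1O
F10 | step 7 | methyl 5-chloro-4-({5-chloro-3-[chloro(methoxy)methyl]-4-ethoxy-2-hydroxy-6-methylbenzoyl}oxy)-2-hydroxy-3,6-dimethylbenzoate (racemic) | COC(=O)c1c(C)c(Cl)c(OC(=O)c2c(C)c(Cl)c(OCC)c(C(Cl)OC)c2O)c(C)c1O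
F11 | step 7 | methyl 5-chloro-4-[(5-chloro-4-ethoxy-3-formyl-2-hydroxy-6-methylbenzoyl)oxy]-2-hydroxy-3,6-dimethylbenzoate | COC(=O)c1c(C)c(Cl)c(OC(=O)c2c(C)c(Cl)c(OCC)c(C=O)c2O)c(C)c1O
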